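The pyran ring C is disconnected at the C4–C4a bond: C4 goes back to the terminal carbon of an oxirane and C4a to an unsubstituted carbon of ring A. The precursor is an acyclic 3,5-bis(benzyloxy)phenyl ether whose benzylic carbon (C2) carries ring B and an oxirane (C3, C4), both stereocentres already set. An AuCl3-catalysed 6-endo epoxide–arene Friedel–Crafts cyclization closes ring C and frees the C3 hydroxyl in one operation. It exploits the phloroglucinol pattern of ring A: C4a lies ortho to O1 and to the C5 oxygen and para to the C7 oxygen, and the two ortho carbons of the ether are equivalent. Acylation and hydrogenolysis finish the route.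

Key step: step 4

Remark on the chemistry: compounds 1, 4 and 7 are taken as commercially available.

Step 1
Reactants: 1 3,4,5-tris(benzyloxy)benzaldehyde
Product: 2 rac-1-[3,4,5-tris(benzyloxy)phenyl]prop-2-en-1-ol
Conditions: vinylmagnesium bromide, THF, −78 °C to 0 °C; then sat. aq NH4Cl
Reagents that add atoms: vinylmagnesium bromide, C=C[Mg]Br
Why: Grignard 1,2-addition to the non-enolizable aryl aldehyde should give the secondary allylic alcohol as a racemate, whose stereocentre is sorted out in step 2.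

Step 2
Reactants: 2 rac-1-[3,4,5-tris(benzyloxy)phenyl]prop-2-en-1-ol
Product: 3 (S)-[(2R)-oxiran-2-yl][3,4,5-tris(benzyloxy)phenyl]methanol
Conditions: Ti(OiPr)4 (0.2 equiv), L-(+)-DIPT (0.3 equiv), t-BuOOH (0.45 equiv), 4 Å MS, CH2Cl2, −20 °C
Reagents that add atoms: tert-butyl hydroperoxide, CC(C)(C)OO
Why: In this Sharpless kinetic resolution the tartrate–titanium complex should epoxidize the (R)-enantiomer of 2 much faster than the (S)-enantiomer, on the alkene face fixed by L-(+)-DIPT and with erythro selectivity, so that stopping below half conversion gives the (R)-oxirane next to a carbinol that is now named (S) only because the oxiranyl group outranks the aryl group, while (S)-2 stays behind and is removed by chromatography.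

Step 3
Reactants: 3 (S)-[(2R)-oxiran-2-yl][3,4,5-tris(benzyloxy)phenyl]methanol; 4 3,5-bis(benzyloxy)phenol
Product: 5 (2R)-2-[(R)-[3,5-bis(benzyloxy)phenoxy][3,4,5-tris(benzyloxy)phenyl]methyl]oxirane
Conditions: PPh3, DIAD, toluene, 0 °C to rt
Reagents that add atoms: none
Why: In this Mitsunobu etherification the phenol should displace the oxyphosphonium-activated benzylic hydroxyl by SN2 with inversion, turning the erythro epoxy alcohol into the threo aryl ether with (R) configuration at the future C2 while the oxirane stays untouched under the neutral conditions.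

Step 4
Reactants: 5 (2R)-2-[(R)-[3,5-bis(benzyloxy)phenoxy][3,4,5-tris(benzyloxy)phenyl]methyl]oxirane
Product: 6 (2R,3R)-5,7-bis(benzyloxy)-2-[3,4,5-tris(benzyloxy)phenyl]chroman-3-ol
Conditions: AuCl3 (5 mol %), AgOSO2CF3 (15 mol %), ClCH2CH2Cl, 0 °C to rt
Reagents that add atoms: none
Why: The AuCl3/AgOSO2CF3 pair generates a cationic trivalent gold Lewis acid that binds the oxirane oxygen, and the ring A carbon ortho to the ether oxygen (the future C4a, also ortho to C5–OBn and para to C7–OBn) attacks the terminal oxirane CH2 (the future C4) in an SN2-like Friedel–Crafts alkylation, after which proton loss rearomatizes ring A and frees the C3 hydroxyl. The closest known reaction type is the Lewis-acid-catalysed intramolecular epoxide–arene cycloalkylation of aryl glycidyl ethers to chroman-3-ols. Ring C closes in the 6-endo-tet mode with respect to the oxirane. No new stereocentre is formed: C2 and C3 come unchanged from 5 because neither the C2–O1 nor the C3–O bond is broken, so the threo ether maps onto the 2,3-cis chroman. The step needs attack at the terminal instead of the internal oxirane carbon (6-endo over 5-exo), which the primary character of that carbon and the inductive deactivation of the internal carbon by the neighbouring aryloxy-bearing carbon should secure, and it needs no site selection on ring A since its two ortho carbons are equivalent. Ring B should not compete because it would have to close a five-membered carbocycle in a 5-endo mode, and the mild catalyst should leave the benzylic C2–O bond and the benzyl ethers intact.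

Step 5
Reactants: 7 methyl 3,4-dihydroxy-5-methoxybenzoate
Product: 8 methyl 3,4-bis(benzyloxy)-5-methoxybenzoate
Conditions: BnBr, K2CO3, DMF, 60 °C
Reagents that add atoms: benzyl bromide, BrCc1ccccc1
Why: Williamson ether synthesis on the two phenoxides should proceed cleanly, since the methyl ester and the methyl ether are inert to K2CO3 in DMF.

Step 6
Reactants: 8 methyl 3,4-bis(benzyloxy)-5-methoxybenzoate
Product: 9 3,4-bis(benzyloxy)-5-methoxybenzoic acid
Conditions: LiOH, THF/MeOH/H2O, 50 °C; then 1 M HCl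
Reagents that add atoms: lithium hydroxide, [Li+].[OH-]
Why: Ester saponification by hydroxide addition–elimination should free the acid, since benzyl and methyl aryl ethers do not react with aqueous base.

Step 7
Reactants: 6 (2R,3R)-5,7-bis(benzyloxy)-2-[3,4,5-tris(benzyloxy)phenyl]chroman-3-ol; 9 3,4-bis(benzyloxy)-5-methoxybenzoic acid
Product: 10 (2R,3R)-5,7-bis(benzyloxy)-2-[3,4,5-tris(benzyloxy)phenyl]chroman-3-yl 3,4-bis(benzyloxy)-5-methoxybenzoate
Conditions: DCC, DMAP (cat.), CH2Cl2, 0 °C to rt
Reagents that add atoms: none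
Why: Steglich esterification with DMAP as acyl-transfer catalyst should acylate the hindered C3 hydroxyl at its O–H bond, so that neither stereocentre is touched.

Step 8
Reactants: 10 (2R,3R)-5,7-bis(benzyloxy)-2-[3,4,5-tris(benzyloxy)phenyl]chroman-3-yl 3,4-bis(benzyloxy)-5-methoxybenzoate
Product: 11 (−)-epigallocatechin 3-(3-methyl-gallate), (2R,3R)-5,7-dihydroxy-2-(3,4,5-trihydroxyphenyl)chroman-3-yl 3,4-dihydroxy-5-methoxybenzoate
Conditions: H2 (1 atm), Pd(OH)2/C, THF/MeOH, rt
Reagents that add atoms: none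
Why: Catalytic hydrogenolysis should cleave all seven benzyl ethers under neutral conditions at room temperature, where the aryl ester, the methyl ether, the cyclic C2–O1 bond and both stereocentres are expected to persist.

Compound list
1 | 3,4,5-tris(benzyloxy)benzaldehyde | O=Cc1cc(OCc2ccccc2)c(OCc2ccccc2)c(OCc2ccccc2)c1 | starting material
2 | rac-1-[3,4,5-tris(benzyloxy)phenyl]prop-2-en-1-ol | OC(C=C)c1cc(OCc2ccccc2)c(OCc2ccccc2)c(OCc2ccccc2)c1 | intermediate
3 | (S)-[(2R)-oxiran-2-yl][3,4,5-tris(benzyloxy)phenyl]methanol | O[C@@H](c1cc(OCc2ccccc2)c(OCc2ccccc2)c(OCc2ccccc2)c1)[C@H]1CO1 | intermediate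
4 | 3,5-bis(benzyloxy)phenol | Oc1cc(OCc2ccccc2)cc(OCc2ccccc2)c1 | starting material
5 | (2R)-2-[(R)-[3,5-bis(benzyloxy)phenoxy][3,4,5-tris(benzyloxy)phenyl]methyl]oxirane | C(c1ccccc1)Oc1cc(OCc2ccccc2)cc(O[C@H](c2cc(OCc3ccccc3)c(OCc3ccccc3)c(OCc3ccccc3)c2)[C@H]2CO2)c1 | intermediate
6 | (2R,3R)-5,7-bis(benzyloxy)-2-[3,4,5-tris(benzyloxy)phenyl]chroman-3-ol | O[C@@H]1Cc2c(OCc3ccccc3)cc(OCc3ccccc3)cc2O[C@@H]1c1cc(OCc2ccccc2)c(OCc2ccccc2)c(OCc2ccccc2)c1 | intermediate
7 | methyl 3,4-dihydroxy-5-methoxybenzoate | COC(=O)c1cc(O)c(O)c(OC)c1 | starting material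
8 | methyl 3,4-bis(benzyloxy)-5-methoxybenzoate | COC(=O)c1cc(OCc2ccccc2)c(OCc2ccccc2)c(OC)c1 | intermediate
9 | 3,4-bis(benzyloxy)-5-methoxybenzoic acid | OC(=O)c1cc(OCc2ccccc2)c(OCc2ccccc2)c(OC)c1 | intermediate
10 | (2R,3R)-5,7-bis(benzyloxy)-2-[3,4,5-tris(benzyloxy)phenyl]chroman-3-yl 3,4-bis(benzyloxy)-5-methoxybenzoate | COc1cc(C(=O)O[C@@H]2Cc3c(OCc4ccccc4)cc(OCc4ccccc4)cc3O[C@@H]2c2cc(OCc3ccccc3)c(OCc3ccccc3)c(OCc3ccccc3)c2)cc(OCc2ccccc2)c1OCc1ccccc1 | intermediate
11 | (−)-epigallocatechin 3-(3-methyl-gallate) | COc1cc(C(=O)O[C@@H]2Cc3c(O)cc(O)cc3O[C@@H]2c2cc(O)c(O)c(O)c2)cc(O)c1O | target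

Total step count: 8
Longest linear sequence: 6 (steps 1, 2, 3, 4, 7, 8)

Steps most likely to fail

Step 3. The activated benzylic oxyphosphonium ion may ionize toward a cation stabilized by ring B before the phenol attacks, which would erode the inversion and the diastereomeric purity at the future C2. The fallback forms the benzylic C–O bond by SN2 opening of an epoxide and creates the threo relationship by inversion at the other carbon. It sets out from 2 (the racemate or the (S)-enantiomer left over from step 2, since its stereocentre is erased) and comes back at 5. A Ph3SiOReO3-catalysed 1,3-transposition of the allylic alcohol (Et2O, 0 °C) should give the conjugated (E)-3-[3,4,5-tris(benzyloxy)phenyl]prop-2-en-1-ol F1. Katsuki–Sharpless epoxidation (Ti(OiPr)4, L-(+)-DIPT, t-BuOOH, 4 Å MS, CH2Cl2, −20 °C) should give [(2S,3S)-3-[3,4,5-tris(benzyloxy)phenyl]oxiran-2-yl]methanol F2. The phenoxide of 4 (NaOH, dioxane/H2O, 70 °C) should open the benzylic carbon with inversion to (2S,3R)-3-[3,5-bis(benzyloxy)phenoxy]-3-[3,4,5-tris(benzyloxy)phenyl]propane-1,2-diol F3. Selective primary benzoylation (BzCl, 2,4,6-collidine, CH2Cl2, −40 °C) should give (2S,3R)-3-[3,5-bis(benzyloxy)phenoxy]-2-hydroxy-3-[3,4,5-tris(benzyloxy)phenyl]propyl benzoate F4, and mesylation (MsCl, Et3N, CH2Cl2, 0 °C) should give (2S,3R)-3-[3,5-bis(benzyloxy)phenoxy]-2-[(methylsulfonyl)oxy]-3-[3,4,5-tris(benzyloxy)phenyl]propyl benzoate F5. K2CO3 in MeOH then removes the benzoate, and the primary alkoxide displaces the mesylate with inversion at the secondary carbon, which should deliver 5.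

Step 4. The Lewis acid may ionize the benzylic C2–O ether (loss of configuration at C2 or fragmentation), ring A may attack the internal oxirane carbon, or the oxirane may isomerize to a carbonyl compound by hydride shift. The fallback reverses the polarity of ring A and forms the same bond by an aryl anion. It sets out from 3 and 4 and comes back at 6. Ortho-bromination of 4 (NBS, cat. i-Pr2NH, CH2Cl2, 0 °C) should give 2-bromo-3,5-bis(benzyloxy)phenol F6. Mitsunobu coupling with 3 under the conditions of step 3 should give (2R)-2-[(R)-[2-bromo-3,5-bis(benzyloxy)phenoxy][3,4,5-tris(benzyloxy)phenyl]methyl]oxirane F7. MgBr2·OEt2 (THF, 0 °C) should open the oxirane at its terminal carbon to (1R,2S)-3-bromo-1-[2-bromo-3,5-bis(benzyloxy)phenoxy]-1-[3,4,5-tris(benzyloxy)phenyl]propan-2-ol F8, kept as its magnesium alkoxide. n-BuLi at −78 °C then effects bromine–lithium exchange on ring A and a Parham cycloalkylation (6-exo-tet displacement of the primary bromide by the aryllithium), which should give 6 after aqueous work-up.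

Step 2. The terminal alkene reacts slowly, so the rate difference between the two enantiomers may be too small at the conversion needed, and the product oxirane may be opened by the Ti(OiPr)4/tartrate system during the long reaction time. The fallback separates the resolution from the epoxidation and uses a hydrolase. It sets out from 2 and comes back at 3. Lipase-catalysed transesterification (immobilized lipase B from Candida antarctica, vinyl acetate, MTBE, 30 °C) should acylate the (R)-enantiomer to (R)-1-[3,4,5-tris(benzyloxy)phenyl]prop-2-en-1-yl acetate F9, which is separated from unreacted (S)-2. Methanolysis (K2CO3, MeOH, rt) should give (R)-1-[3,4,5-tris(benzyloxy)phenyl]prop-2-en-1-ol F10. This single enantiomer is then epoxidized in the matched sense (Ti(OiPr)4, L-(+)-DIPT, t-BuOOH, 4 Å MS, CH2Cl2, −20 °C) to full conversion, which should give 3.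

Further compounds
F1 | step 3 | (E)-3-[3,4,5-tris(benzyloxy)phenyl]prop-2-en-1-ol | OC/C=C/c1cc(OCc2ccccc2)c(OCc2ccccc2)c(OCc2ccccc2)c1
F2 | step 3 | [(2S,3S)-3-[3,4,5-tris(benzyloxy)phenyl]oxiran-2-yl]methanol | OC[C@@H]1O[C@H]1c1cc(OCc2ccccc2)c(OCc2ccccc2)c(OCc2ccccc2)c1
F3 | step 3 | (2S,3R)-3-[3,5-bis(benzyloxy)phenoxy]-3-[3,4,5-tris(benzyloxy)phenyl]propane-1,2-diol | OC[C@H](O)[C@H](Oc1cc(OCc2ccccc2)cc(OCc2ccccc2)c1)c1cc(OCc2ccccc2)c(OCc2ccccc2)c(OCc2ccccc2)c1
F4 | step 3 | (2S,3R)-3-[3,5-bis(benzyloxy)phenoxy]-2-hydroxy-3-[3,4,5-tris(benzyloxy)phenyl]propyl benzoate | O=C(OC[C@H](O)[C@H](Oc1cc(OCc2ccccc2)cc(OCc2ccccc2)c1)c1cc(OCc2ccccc2)c(OCc2ccccc2)c(OCc2ccccc2)c1)c1ccccc1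
F5 | step 3 | (2S,3R)-3-[3,5-bis(benzyloxy)phenoxy]-2-[(methylsulfonyl)oxy]-3-[3,4,5-tris(benzyloxy)phenyl]propyl benzoate | O=C(OC[C@H](OS(C)(=O)=O)[C@H](Oc1cc(OCc2ccccc2)cc(OCc2ccccc2)c1)c1cc(OCc2ccccc2)c(OCc2ccccc2)c(OCc2ccccc2)c1)c1ccccc1
F6 | step 4 | 2-bromo-3,5-bis(benzyloxy)phenol | Oc1cc(OCc2ccccc2)cc(OCc2ccccc2)c1Br
F7 | step 4 | (2R)-2-[(R)-[2-bromo-3,5-bis(benzyloxy)phenoxy][3,4,5-tris(benzyloxy)phenyl]methyl]oxirane | Brc1c(OCc2ccccc2)cc(OCc2ccccc2)cc1O[C@H](c1cc(OCc2ccccc2)c(OCc2ccccc2)c(OCc2ccccc2)c1)[C@H]1CO1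
F8 | step 4 | (1R,2S)-3-bromo-1-[2-bromo-3,5-bis(benzyloxy)phenoxy]-1-[3,4,5-tris(benzyloxy)phenyl]propan-2-ol | Brc1c(OCc2ccccc2)cc(OCc2ccccc2)cc1O[C@H](c1cc(OCc2ccccc2)c(OCc2ccccc2)c(OCc2ccccc2)c1)[C@H](O)CBr
F9 | step 2 | (R)-1-[3,4,5-tris(benzyloxy)phenyl]prop-2-en-1-yl acetate | CC(=O)O[C@H](C=C)c1cc(OCc2ccccc2)c(OCc2ccccc2)c(OCc2ccccc2)c1
F10 | step 2 | (R)-1-[3,4,5-tris(benzyloxy)phenyl]prop-2-en-1-ol | O[C@H](C=C)c1cc(OCc2ccccc2)c(OCc2ccccc2)c(OCc2ccccc2)c1
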